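Locants: C1–C5 = pent-2-enoic acid chain (C1 = CO2H, C5 carries the furan-3-yl ring). C1'–C15' = side chain on C2 (C3' = stereocentre bearing isopropenyl, C15' = CH2OH).
Cuts: C2=C3 and C2–C1' (alkylated phosphonoacetate, Z-selective Horner–Wadsworth–Emmons); the sp3–sp2 bond C8'–C9' (Zweifel olefination); C7'–C8', C5'=C6' and C3'–isopropenyl in the C1'–C8' half; C13'=C14' and C10'–CH3 in the C9'–C15' half.
Forward: a temporary δ-lactone ring tells the two two-carbon arms at C3' apart and is opened to a C1'–C8' pinacol boronic ester with chloride as placeholder on C1'. Pent-4-yn-1-ol gives the C9'–C15' E-alkenyl iodide, the two halves are joined, and the chloride end is then extended by C2/C1 and the purchased furan ring.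
Enabling feature: the acyclic alkene C9'H=C10'(CH3) is Z, and C9' carries only H and the unbranched C8'H2. C8' can therefore ride on boron as a primary migrating group and C9' can be the α-carbon of an alkenyl boronate. An anti 1,2-shift plus an anti boron–iodine elimination turn the E-alkenyl metal, which syn-methylalumination of a terminal alkyne gives reliably, into the Z-alkene.
Stereochemistry: C3' (R) from a rhodium/(R)-BINAP 1,4-addition; 5'E from a stabilised Wittig ylide; 13'Z and 2Z from Still–Gennari olefinations; 9'Z from E-selective carboalumination followed by the stereoinvertive coupling.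

Key step: step 14

Assumption: the SMILES is read as 3'R, 2Z, 5'E, 9'Z, 13'Z, and all compounds marked as starting materials are taken to be purchasable.

Step 1
Reactants: 1 5,6-dihydro-2H-pyran-2-one; 2 potassium trifluoro(prop-1-en-2-yl)borate
Product: 3 (4R)-4-(prop-1-en-2-yl)oxan-2-one
Conditions: [Rh(cod)2]PF6 (3 mol %), (R)-BINAP (3.3 mol %), toluene/H2O 20:1, 105 °C
Reagents that add atoms: none
Why: Hayashi–Miyaura asymmetric 1,4-addition: the isopropenylrhodium species formed by transmetalation adds to the s-trans-locked unsaturated lactone on the face left open by (R)-BINAP, which by the model established for cyclic enones and unsaturated lactones should set C4 as R, and water releases the product from the rhodium enolate.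

Step 2
Reactants: 3 (4R)-4-(prop-1-en-2-yl)oxan-2-one
Product: 4 (4R)-4-(prop-1-en-2-yl)oxan-2-ol (both anomers)
Conditions: i-Bu2AlH (1.1 equiv), CH2Cl2, −78 °C
Reagents that add atoms: none
Why: Partial lactone reduction: the tetrahedral aluminium hemiacetal is stable at −78 °C and gives the lactol only on work-up, while the 1,1-disubstituted alkene and the β-stereocentre are not touched.

Step 3
Reactants: 4 (4R)-4-(prop-1-en-2-yl)oxan-2-ol; 5 ethyl 2-(triphenyl-λ5-phosphanylidene)propanoate
Product: 6 ethyl (2E,5S)-7-hydroxy-2-methyl-5-(prop-1-en-2-yl)hept-2-enoate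
Conditions: toluene, 90 °C
Reagents that add atoms: none
Why: Wittig olefination of the ring-opened hydroxy aldehyde tautomer by a stabilised α-methyl ylide should give the E-trisubstituted enoate, and the base-free medium keeps the freed hydroxyl from oxa-Michael closure.

Step 4
Reactants: 6 ethyl (2E,5S)-7-hydroxy-2-methyl-5-(prop-1-en-2-yl)hept-2-enoate
Product: 7 (2E,5S)-2-methyl-5-(prop-1-en-2-yl)hept-2-ene-1,7-diol
Conditions: i-Bu2AlH (3.5 equiv), CH2Cl2, −78 to 0 °C
Reagents that add atoms: none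
Why: 1,2-Reduction of an α,β-unsaturated ester by i-Bu2AlH gives the allylic alcohol with the alkene geometry kept, one equivalent being spent on the free hydroxyl.

Step 5
Reactants: 7 (2E,5S)-2-methyl-5-(prop-1-en-2-yl)hept-2-ene-1,7-diol
Product: 8 (2E,5S)-1,7-dichloro-2-methyl-5-(prop-1-en-2-yl)hept-2-ene
Conditions: PPh3 (2.6 equiv), CCl4, reflux
Reagents that add atoms: tetrachloromethane ClC(Cl)(Cl)Cl
Why: Appel chlorination: both primary alkoxyphosphonium ions are displaced by chloride in SN2 fashion, so the allylic terminus is not transposed and the E geometry is kept.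

Step 6
Reactants: 8 (2E,5S)-1,7-dichloro-2-methyl-5-(prop-1-en-2-yl)hept-2-ene; 9 2,2'-methylenebis(4,4,5,5-tetramethyl-1,3,2-dioxaborolane)
Product: 11 2-[(3E,6S)-8-chloro-3-methyl-6-(prop-1-en-2-yl)oct-3-en-1-yl]-4,4,5,5-tetramethyl-1,3,2-dioxaborolane, via sodium borylmethanide 10 (not isolated)
Conditions: 9 (1.2 equiv), NaOt-Bu (1.3 equiv), THF, 0 °C; then 8, 0 °C to rt
Reagents that add atoms: none
Why: Deborylative alkylation of a geminal bis(boronate): tert-butoxide takes off one boryl group and the α-boryl carbanion 10 displaces the primary allylic chloride by SN2 much faster than the unactivated alkyl chloride, which adds the last carbon together with its boron in one operation.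

Step 7
Reactants: 12 pent-4-yn-1-ol
Product: 14 (4E)-5-iodo-4-methylpent-4-en-1-ol, via dimethylalkenylalane 13 (not isolated)
Conditions: Me3Al (3 equiv), Cp2ZrCl2 (0.25 equiv), CH2Cl2, 0 °C to rt; then I2, THF, −30 °C
Reagents that add atoms: trimethylaluminium C[Al](C)C; iodine II
Why: Negishi zirconium-catalysed methylalumination adds methyl and aluminium syn across the terminal alkyne with aluminium at the terminal carbon, and iodinolysis with retention gives the E-alkenyl iodide.

Step 8
Reactants: 14 (4E)-5-iodo-4-methylpent-4-en-1-ol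
Product: 15 (4E)-5-iodo-4-methylpent-4-enal
Conditions: Dess–Martin periodinane, CH2Cl2, rt
Reagents that add atoms: none
Why: Dess–Martin oxidation stops at the aldehyde under near-neutral conditions and leaves the alkenyl iodide alone.

Step 9
Reactants: 15 (4E)-5-iodo-4-methylpent-4-enal; 16 ethyl 2-[bis(2,2,2-trifluoroethoxy)phosphoryl]propanoate
Product: 18 ethyl (2Z,6E)-7-iodo-2,6-dimethylhepta-2,6-dienoate, via potassium phosphonate carbanion 17 (not isolated)
Conditions: KN(SiMe3)2, 18-crown-6, THF, −78 °C; then 15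
Reagents that add atoms: none
Why: Still–Gennari olefination: the electron-poor trifluoroethyl phosphonate with a dissociated potassium counter-ion makes elimination from the kinetically formed adduct fast, which should place the ester cis to the chain (Z).

Step 10
Reactants: 18 ethyl (2Z,6E)-7-iodo-2,6-dimethylhepta-2,6-dienoate
Product: 19 (2Z,6E)-7-iodo-2,6-dimethylhepta-2,6-dien-1-ol
Conditions: i-Bu2AlH (2.3 equiv), CH2Cl2, −78 °C
Reagents that add atoms: none
Why: 1,2-Reduction of the enoate keeps the Z geometry, and the alkenyl iodide is inert to i-Bu2AlH at −78 °C.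

Step 11
Reactants: 19 (2Z,6E)-7-iodo-2,6-dimethylhepta-2,6-dien-1-ol
Product: 20 tert-butyl{[(2Z,6E)-7-iodo-2,6-dimethylhepta-2,6-dien-1-yl]oxy}dimethylsilane
Conditions: t-BuMe2SiCl, imidazole, CH2Cl2, rt
Reagents that add atoms: tert-butyldimethylsilyl chloride CC(C)(C)[Si](C)(C)Cl
Why: Standard silylation masks the acidic hydroxyl before lithiation, and the silyl ether withstands t-BuLi at −78 °C, I2/NaOMe and the later carbanion steps.

Step 12
Reactants: 21 3-bromofuran; 22 oxetane
Product: 24 3-(furan-3-yl)propan-1-ol, via furan-3-yllithium 23 (not isolated)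
Conditions: n-BuLi, THF, −78 °C; then 22, BF3·OEt2, −78 °C
Reagents that add atoms: none
Why: Bromine–lithium exchange at −78 °C, below the temperature at which furan-3-yllithium rearranges to the 2-lithio isomer, followed by BF3-assisted SN2 opening of oxetane gives the three-carbon alcohol in one flask.

Step 13
Reactants: 24 3-(furan-3-yl)propan-1-ol
Product: 25 3-(furan-3-yl)propanal
Conditions: Dess–Martin periodinane, CH2Cl2, 0 °C to rt
Reagents that add atoms: none
Why: Dess–Martin oxidation gives the aldehyde without strong acid or electrophilic halogen, both of which would attack the furan ring.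

Step 14
Reactants: 20 tert-butyl{[(2Z,6E)-7-iodo-2,6-dimethylhepta-2,6-dien-1-yl]oxy}dimethylsilane; 11 2-[(3E,6S)-8-chloro-3-methyl-6-(prop-1-en-2-yl)oct-3-en-1-yl]-4,4,5,5-tetramethyl-1,3,2-dioxaborolane
Product: 29 tert-butyl{[(2Z,6Z,10E,13S)-15-chloro-2,6,10-trimethyl-13-(prop-1-en-2-yl)pentadeca-2,6,10-trien-1-yl]oxy}dimethylsilane, via alkenyllithium 26 (not isolated), via lithium boronate complex 27 (not isolated), via beta-iodo boronic ester 28 (not isolated)
Conditions: 20 (1.2 equiv), t-BuLi (2.4 equiv), Et2O, −78 °C; 11 (1.0 equiv), THF, −78 to 0 °C; I2 (1.3 equiv), THF, −78 °C; NaOMe (3 equiv), MeOH, −78 °C to rt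
Reagents that add atoms: none
Why: Zweifel olefination: the configurationally stable E-alkenyllithium 26 adds to the empty orbital on boron of 11 faster than to the carbon–chlorine bond, and I2 then attacks the electron-rich alkenyl boronate 27 at its methyl-bearing β-carbon, which triggers the 1,2-metalate shift of the primary CH2 group from boron to the α-carbon antiperiplanar to the iodonium bridge. Methoxide then binds to boron in 28 and boron and iodine leave antiperiplanar, so that one anti addition plus one anti elimination swap the substituents on the former α-carbon and the E-alkenyl metal from syn-carboalumination is delivered as the Z-trisubstituted alkene. The closest known reaction type is the transition-metal-free coupling of primary and secondary alkyl pinacol boronic esters with alkenyllithiums under I2/NaOMe. No ring is closed and no lasting stereocentre is made: the two transient stereocentres of 28 are fixed relative to each other by the anti migration, both face isomers converge on the same alkene, and the existing stereocentre lies five bonds from boron and is not touched. The step needs I2 to choose one of five C=C bonds, which the negative charge of the borate secures by making its alkene by far the best nucleophile at −78 °C, and it needs carbon alone to migrate, which the two non-migrating pinacol oxygen ligands secure. It thus joins the C12 and C9 halves and sets the least accessible alkene geometry in one flask, the boron helper leaving in the same operation.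

Step 15
Reactants: 29 tert-butyl{[(2Z,6Z,10E,13S)-15-chloro-2,6,10-trimethyl-13-(prop-1-en-2-yl)pentadeca-2,6,10-trien-1-yl]oxy}dimethylsilane
Product: 30 tert-butyl{[(2Z,6Z,10E,13S)-15-iodo-2,6,10-trimethyl-13-(prop-1-en-2-yl)pentadeca-2,6,10-trien-1-yl]oxy}dimethylsilane
Conditions: NaI (5 equiv), 2-butanone, reflux
Reagents that add atoms: sodium iodide [Na+].[I-]
Why: Finkelstein exchange at the primary chloride is driven by precipitation of NaCl and touches neither the alkenes nor the silyl ether.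

Step 16
Reactants: 30 tert-butyl{[(2Z,6Z,10E,13S)-15-iodo-2,6,10-trimethyl-13-(prop-1-en-2-yl)pentadeca-2,6,10-trien-1-yl]oxy}dimethylsilane; 31 methyl 2-[bis(2,2,2-trifluoroethoxy)phosphoryl]acetate
Product: 33 methyl (5R,7E,11Z,15Z)-2-[bis(2,2,2-trifluoroethoxy)phosphoryl]-17-[(tert-butyldimethylsilyl)oxy]-8,12,16-trimethyl-5-(prop-1-en-2-yl)heptadeca-7,11,15-trienoate (both epimers at C2), via sodium phosphonate carbanion 32 (not isolated)
Conditions: 31 (2 equiv), NaH (1.9 equiv), THF/DMSO, 0 °C; then 30, rt to 45 °C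
Reagents that add atoms: none
Why: SN2 alkylation of the stabilised phosphonoacetate carbanion, used in excess to suppress double alkylation, by a primary iodide in a dipolar aprotic medium; the new centre forms as both epimers and is destroyed in the next step.

Step 17
Reactants: 33 methyl (5R,7E,11Z,15Z)-2-[bis(2,2,2-trifluoroethoxy)phosphoryl]-17-[(tert-butyldimethylsilyl)oxy]-8,12,16-trimethyl-5-(prop-1-en-2-yl)heptadeca-7,11,15-trienoate; 25 3-(furan-3-yl)propanal
Product: 35 methyl (2Z)-2-[(3R,5E,9Z,13Z)-15-[(tert-butyldimethylsilyl)oxy]-6,10,14-trimethyl-3-(prop-1-en-2-yl)pentadeca-5,9,13-trien-1-yl]-5-(furan-3-yl)pent-2-enoate, via potassium phosphonate carbanion 34 (not isolated)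
Conditions: KN(SiMe3)2, 18-crown-6, THF, −78 °C; then 25
Reagents that add atoms: none
Why: Still–Gennari olefination of an α-alkylated trifluoroethyl phosphonoacetate with an unbranched aliphatic aldehyde should place the ester cis to the furylethyl chain (2Z) under kinetic control.

Step 18
Reactants: 35 methyl (2Z)-2-[(3R,5E,9Z,13Z)-15-[(tert-butyldimethylsilyl)oxy]-6,10,14-trimethyl-3-(prop-1-en-2-yl)pentadeca-5,9,13-trien-1-yl]-5-(furan-3-yl)pent-2-enoate
Product: 36 methyl (2Z)-5-(furan-3-yl)-2-[(3R,5E,9Z,13Z)-15-hydroxy-6,10,14-trimethyl-3-(prop-1-en-2-yl)pentadeca-5,9,13-trien-1-yl]pent-2-enoate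
Conditions: Bu4NF, THF, 0 °C to rt
Reagents that add atoms: none
Why: Fluoride-induced desilylation frees the allylic alcohol without acid, so the furan ring, the Z-allylic alcohol and the Z-enoate are preserved.

Step 19
Reactants: 36 methyl (2Z)-5-(furan-3-yl)-2-[(3R,5E,9Z,13Z)-15-hydroxy-6,10,14-trimethyl-3-(prop-1-en-2-yl)pentadeca-5,9,13-trien-1-yl]pent-2-enoate
Product: 38 (2Z)-5-(furan-3-yl)-2-[(3R,5E,9Z,13Z)-15-hydroxy-6,10,14-trimethyl-3-(prop-1-en-2-yl)pentadeca-5,9,13-trien-1-yl]pent-2-enoic acid, via lithium carboxylate 37 (not isolated)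
Conditions: LiOH, THF/MeOH/H2O, 40 °C; then 1 M HCl to pH 4, 0 °C
Reagents that add atoms: lithium hydroxide [Li+].[OH-]
Why: Saponification by acyl–oxygen cleavage does not involve the C2=C3 bond, so the Z geometry is kept, and the brief cold acidification to pH 4 is tolerated by the furan ring and the allylic alcohol.

Compound list
1 | 5,6-dihydro-2H-pyran-2-one | O=C1C=CCCO1 | starting material
2 | potassium trifluoro(prop-1-en-2-yl)borate | C=C(C)[B-](F)(F)F.[K+] | starting material
3 | (4R)-4-(prop-1-en-2-yl)oxan-2-one | C=C(C)[C@H]1CC(=O)OCC1 | intermediate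
4 | (4R)-4-(prop-1-en-2-yl)oxan-2-ol (both anomers) | C=C(C)[C@H]1CC(O)OCC1 | intermediate
5 | ethyl 2-(triphenyl-λ5-phosphanylidene)propanoate | CCOC(=O)C(C)=P(c1ccccc1)(c1ccccc1)c1ccccc1 | starting material
6 | ethyl (2E,5S)-7-hydroxy-2-methyl-5-(prop-1-en-2-yl)hept-2-enoate | C=C(C)[C@@H](C/C=C(\C)C(=O)OCC)CCO | intermediate
7 | (2E,5S)-2-methyl-5-(prop-1-en-2-yl)hept-2-ene-1,7-diol | C=C(C)[C@@H](C/C=C(\C)CO)CCO | intermediate
8 | (2E,5S)-1,7-dichloro-2-methyl-5-(prop-1-en-2-yl)hept-2-ene | C=C(C)[C@@H](C/C=C(\C)CCl)CCCl | intermediate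
9 | 2,2'-methylenebis(4,4,5,5-tetramethyl-1,3,2-dioxaborolane) | CC1(C)OB(CB2OC(C)(C)C(C)(C)O2)OC1(C)C | starting material
10 | sodium (4,4,5,5-tetramethyl-1,3,2-dioxaborolan-2-yl)methanide | [Na+].[CH2-]B1OC(C)(C)C(C)(C)O1 | intermediate
11 | 2-[(3E,6S)-8-chloro-3-methyl-6-(prop-1-en-2-yl)oct-3-en-1-yl]-4,4,5,5-tetramethyl-1,3,2-dioxaborolane | C=C(C)[C@@H](C/C=C(\C)CCB1OC(C)(C)C(C)(C)O1)CCCl | intermediate
12 | pent-4-yn-1-ol | C#CCCCO | starting material
13 | [(1E)-5-(dimethylalumanyloxy)-2-methylpent-1-en-1-yl]dimethylalumane | C[Al](C)/C=C(\C)CCCO[Al](C)C | intermediate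
14 | (4E)-5-iodo-4-methylpent-4-en-1-ol | I/C=C(\C)CCCO | intermediate
15 | (4E)-5-iodo-4-methylpent-4-enal | I/C=C(\C)CCC=O | intermediate
16 | ethyl 2-[bis(2,2,2-trifluoroethoxy)phosphoryl]propanoate | CCOC(=O)C(C)P(=O)(OCC(F)(F)F)OCC(F)(F)F | starting material
17 | potassium salt of 16 (carbanion at C2) | [K+].CCOC(=O)[C-](C)P(=O)(OCC(F)(F)F)OCC(F)(F)F | intermediate
18 | ethyl (2Z,6E)-7-iodo-2,6-dimethylhepta-2,6-dienoate | I/C=C(\C)CC/C=C(/C)C(=O)OCC | intermediate
19 | (2Z,6E)-7-iodo-2,6-dimethylhepta-2,6-dien-1-ol | I/C=C(\C)CC/C=C(/C)CO | intermediate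
20 | tert-butyl{[(2Z,6E)-7-iodo-2,6-dimethylhepta-2,6-dien-1-yl]oxy}dimethylsilane | I/C=C(\C)CC/C=C(/C)CO[Si](C)(C)C(C)(C)C | intermediate
21 | 3-bromofuran | Brc1ccoc1 | starting material
22 | oxetane | C1COC1 | starting material
23 | furan-3-yllithium | [Li]c1ccoc1 | intermediate
24 | 3-(furan-3-yl)propan-1-ol | OCCCc1ccoc1 | intermediate
25 | 3-(furan-3-yl)propanal | O=CCCc1ccoc1 | intermediate
26 | {(1E,5Z)-7-[(tert-butyldimethylsilyl)oxy]-2,6-dimethylhepta-1,5-dien-1-yl}lithium | [Li]/C=C(\C)CC/C=C(/C)CO[Si](C)(C)C(C)(C)C | intermediate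
27 | lithium pinacolato borate carrying the (1E,5Z)-dienyl group of 26 and the (3E,6S)-octenyl group of 11 on boron | [Li+].C=C(C)[C@@H](C/C=C(\C)CC[B-]1(/C=C(\C)CC/C=C(/C)CO[Si](C)(C)C(C)(C)C)OC(C)(C)C(C)(C)O1)CCCl | intermediate
28 | β-iodoalkyl pinacol boronic ester from anti iodination/1,2-shift (two face isomers with the same relative configuration at the C–B and C–I carbons, one drawn) | C=C(C)[C@@H](C/C=C(\C)CC[C@H](B1OC(C)(C)C(C)(C)O1)[C@](I)(C)CC/C=C(/C)CO[Si](C)(C)C(C)(C)C)CCCl | intermediate
29 | tert-butyl{[(2Z,6Z,10E,13S)-15-chloro-2,6,10-trimethyl-13-(prop-1-en-2-yl)pentadeca-2,6,10-trien-1-yl]oxy}dimethylsilane | C=C(C)[C@@H](C/C=C(\C)CC/C=C(/C)CC/C=C(/C)CO[Si](C)(C)C(C)(C)C)CCCl | intermediate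
30 | tert-butyl{[(2Z,6Z,10E,13S)-15-iodo-2,6,10-trimethyl-13-(prop-1-en-2-yl)pentadeca-2,6,10-trien-1-yl]oxy}dimethylsilane | C=C(C)[C@@H](C/C=C(\C)CC/C=C(/C)CC/C=C(/C)CO[Si](C)(C)C(C)(C)C)CCI | intermediate
31 | methyl 2-[bis(2,2,2-trifluoroethoxy)phosphoryl]acetate | COC(=O)CP(=O)(OCC(F)(F)F)OCC(F)(F)F | starting material
32 | sodium salt of 31 (carbanion at C2) | [Na+].COC(=O)[CH-]P(=O)(OCC(F)(F)F)OCC(F)(F)F | intermediate
33 | methyl (5R,7E,11Z,15Z)-2-[bis(2,2,2-trifluoroethoxy)phosphoryl]-17-[(tert-butyldimethylsilyl)oxy]-8,12,16-trimethyl-5-(prop-1-en-2-yl)heptadeca-7,11,15-trienoate (both epimers at C2) | C=C(C)[C@@H](C/C=C(\C)CC/C=C(/C)CC/C=C(/C)CO[Si](C)(C)C(C)(C)C)CCC(C(=O)OC)P(=O)(OCC(F)(F)F)OCC(F)(F)F | intermediate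
34 | potassium salt of 33 (carbanion at C2) | [K+].C=C(C)[C@@H](C/C=C(\C)CC/C=C(/C)CC/C=C(/C)CO[Si](C)(C)C(C)(C)C)CC[C-](C(=O)OC)P(=O)(OCC(F)(F)F)OCC(F)(F)F | intermediate
35 | methyl (2Z)-2-[(3R,5E,9Z,13Z)-15-[(tert-butyldimethylsilyl)oxy]-6,10,14-trimethyl-3-(prop-1-en-2-yl)pentadeca-5,9,13-trien-1-yl]-5-(furan-3-yl)pent-2-enoate | C=C(C)[C@@H](C/C=C(\C)CC/C=C(/C)CC/C=C(/C)CO[Si](C)(C)C(C)(C)C)CC/C(=C/CCc1ccoc1)C(=O)OC | intermediate
36 | methyl (2Z)-5-(furan-3-yl)-2-[(3R,5E,9Z,13Z)-15-hydroxy-6,10,14-trimethyl-3-(prop-1-en-2-yl)pentadeca-5,9,13-trien-1-yl]pent-2-enoate | C=C(C)[C@@H](C/C=C(\C)CC/C=C(/C)CC/C=C(/C)CO)CC/C(=C/CCc1ccoc1)C(=O)OC | intermediate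
37 | lithium salt of 38 | [Li+].C=C(C)[C@@H](C/C=C(\C)CC/C=C(/C)CC/C=C(/C)CO)CC/C(=C/CCc1ccoc1)C(=O)[O-] | intermediate
38 | (2Z)-5-(furan-3-yl)-2-[(3R,5E,9Z,13Z)-15-hydroxy-6,10,14-trimethyl-3-(prop-1-en-2-yl)pentadeca-5,9,13-trien-1-yl]pent-2-enoic acid (CNP0258614.1) | C=C(C)[C@@H](C/C=C(\C)CC/C=C(/C)CC/C=C(/C)CO)CC/C(=C/CCc1ccoc1)C(=O)O | target

Total step count: 19.
Longest linear sequence: 12 steps (steps 1–6 and 14–19).

Steps most likely to fail

Step 14. The stereospecificity may erode if the tertiary carbon–iodine bond ionises before the anti elimination, and iodine may be consumed by the other alkenes. The fallback replaces the stereoinvertive 1,2-metalate shift by a stereoretentive palladium cross-coupling. It sets out from 12 and 11 and comes back at 29. The methylalumination mixture from 12 (Me3Al, Cp2ZrCl2) is heated so that chelation by the aluminium alkoxide isomerises the alkenylalane, and iodinolysis should give (4Z)-5-iodo-4-methylpent-4-en-1-ol F1. The operations of steps 8 to 11 then carry it through (4Z)-5-iodo-4-methylpent-4-enal F2, ethyl (2Z,6Z)-7-iodo-2,6-dimethylhepta-2,6-dienoate F3 and (2Z,6Z)-7-iodo-2,6-dimethylhepta-2,6-dien-1-ol F4 to tert-butyl{[(2Z,6Z)-7-iodo-2,6-dimethylhepta-2,6-dien-1-yl]oxy}dimethylsilane F5. KHF2 in MeOH/H2O turns 11 into potassium [(3E,6S)-8-chloro-3-methyl-6-(prop-1-en-2-yl)oct-3-en-1-yl]trifluoroborate F6. A Suzuki–Miyaura alkyl–alkenyl coupling of F5 and F6 (PdCl2(dppf), Cs2CO3, toluene/H2O, 80 °C) with retention at the alkenyl carbon returns to 29.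

Step 1. Facial discrimination may be insufficient, or the α-branched alkenylboron reagent may protodeboronate before transmetalation. The fallback replaces asymmetric catalysis by enzymatic desymmetrisation. It sets out from 1 and comes back at 4. Addition of CH2=C(CH3)MgBr in the presence of CuBr·SMe2 and Me3SiCl (THF, −78 °C) gives racemic 4-(prop-1-en-2-yl)oxan-2-one F7, and LiAlH4 reduces it to the prochiral 3-(prop-1-en-2-yl)pentane-1,5-diol F8. A lipase (serine hydrolase class) with vinyl acetate acylates one enantiotopic arm to (3S)-5-hydroxy-3-(prop-1-en-2-yl)pentyl acetate F9, the choice of enzyme deciding which arm reacts. Dess–Martin oxidation gives (3R)-5-oxo-3-(prop-1-en-2-yl)pentyl acetate F10. K2CO3 in MeOH removes the acetate, whereupon the hydroxy aldehyde closes to lactol 4.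

Step 16. The weakly nucleophilic fluorinated phosphonate carbanion may displace the unactivated primary iodide only sluggishly, with competing double alkylation and loss of trifluoroethoxide. The fallback forms the C2–C1' bond by cross-coupling on a preformed alkene instead of by enolate alkylation. It sets out from 30, 31 and 25 and comes back at 35. Aqueous NaOBr brominates 31 twice to methyl 2,2-dibromo-2-[bis(2,2,2-trifluoroethoxy)phosphoryl]acetate F11, and SnCl2 reduces it to methyl 2-bromo-2-[bis(2,2,2-trifluoroethoxy)phosphoryl]acetate F12. Its Horner–Wadsworth–Emmons reaction with 25 (KOt-Bu, 18-crown-6, THF, −78 °C) should give methyl (2E)-2-bromo-5-(furan-3-yl)pent-2-enoate F13, with the ester cis to the chain. Zinc dust with LiCl in THF inserts into 30 to give the alkylzinc iodide F14. A Negishi coupling of F13 and F14 (PdCl2(dppf), THF, rt to 40 °C) with retention returns to 35.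

Further compounds
F1 | step 14 | (4Z)-5-iodo-4-methylpent-4-en-1-ol | I/C=C(/C)CCCO
F2 | step 14 | (4Z)-5-iodo-4-methylpent-4-enal | I/C=C(/C)CCC=O
F3 | step 14 | ethyl (2Z,6Z)-7-iodo-2,6-dimethylhepta-2,6-dienoate | I/C=C(/C)CC/C=C(/C)C(=O)OCC
F4 | step 14 | (2Z,6Z)-7-iodo-2,6-dimethylhepta-2,6-dien-1-ol | I/C=C(/C)CC/C=C(/C)CO
F5 | step 14 | tert-butyl{[(2Z,6Z)-7-iodo-2,6-dimethylhepta-2,6-dien-1-yl]oxy}dimethylsilane | I/C=C(/C)CC/C=C(/C)CO[Si](C)(C)C(C)(C)C
F6 | step 14 | potassium [(3E,6S)-8-chloro-3-methyl-6-(prop-1-en-2-yl)oct-3-en-1-yl]trifluoroborate | [K+].C=C(C)[C@@H](C/C=C(\C)CC[B-](F)(F)F)CCCl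
F7 | step 1 | racemic 4-(prop-1-en-2-yl)oxan-2-one | C=C(C)C1CC(=O)OCC1
F8 | step 1 | 3-(prop-1-en-2-yl)pentane-1,5-diol | C=C(C)C(CCO)CCO
F9 | step 1 | (3S)-5-hydroxy-3-(prop-1-en-2-yl)pentyl acetate | C=C(C)[C@@H](CCO)CCOC(C)=O
F10 | step 1 | (3R)-5-oxo-3-(prop-1-en-2-yl)pentyl acetate | C=C(C)[C@@H](CC=O)CCOC(C)=O
F11 | step 16 | methyl 2,2-dibromo-2-[bis(2,2,2-trifluoroethoxy)phosphoryl]acetate | COC(=O)C(Br)(Br)P(=O)(OCC(F)(F)F)OCC(F)(F)F
F12 | step 16 | methyl 2-bromo-2-[bis(2,2,2-trifluoroethoxy)phosphoryl]acetate | COC(=O)C(Br)P(=O)(OCC(F)(F)F)OCC(F)(F)F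
F13 | step 16 | methyl (2E)-2-bromo-5-(furan-3-yl)pent-2-enoate | COC(=O)/C(Br)=C\CCc1ccoc1
F14 | step 16 | {(3S,5E,9Z,13Z)-15-[(tert-butyldimethylsilyl)oxy]-6,10,14-trimethyl-3-(prop-1-en-2-yl)pentadeca-5,9,13-trien-1-yl}zinc iodide | C=C(C)[C@@H](C/C=C(\C)CC/C=C(/C)CC/C=C(/C)CO[Si](C)(C)C(C)(C)C)CC[Zn]I
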